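## Retrosynthetic overview

1. The last bond is C4–O of the C4–O–C4′ ether: flavan-4-ol 8 (unit B, complete) adds to the o-quinone methide 18 of unit A (C5=O, C4a=C4), released from 16 by a peri O5→O4 pivaloyl shift.
2. The last ring is the pyran ring of unit A (bonds C3–C4 and C2–O1), closed by a catalytic asymmetric formal [4+2] of styrene with the O-silylated salicylaldehyde 13; silicon moves from O1 to O4.
3. 13 comes from 3,4,5-trimethoxyphenol (ortho-formylation, silylation, carbonyl-directed demethylation, pivaloylation); 8 comes from acetophenone 1 via chromone 3, asymmetric phenyl addition, reduction and Mitsunobu inversion.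
4. Ring order: pyran ring of unit B (step 1), then pyran ring of unit A (step 10); both benzene rings are bought.
5. Enabling feature: in ring A the formyl carbon (future C4) sits on C4a between C8a–O1 and C5–O. O1 ortho to the formyl group makes 13 a 1-oxadiene (o-quinone methide) equivalent, O1=C8a–C4a=C4; the C5 oxygen peri to C4 later turns C4 into the quinone methide terminus that accepts 8.

Key step: step 10

Remark: compound 1 and both antipodes of the ligand (step 2) and of the IDPi catalyst (step 10) are taken as purchasable or preparable by known routes. In both steps the antipode that delivers the 2S centre is meant; the sense named in step 2 rests on analogy with cyclic enones, and the sense in step 10 has to be found in a first screen.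

## Route

Step 1
Reactants: 1 1-(6-hydroxy-2,3,4-trimethoxyphenyl)ethan-1-one
Product: 3 5,6,7-trimethoxy-4H-chromen-4-one, via enaminone 2 (not isolated)
Conditions: DMF-DMA, 95 °C; then AcOH, 100 °C
Reagents that add atoms: N,N-dimethylformamide dimethyl acetal, COC(OC)N(C)C
Why: Enaminone formation at the methyl ketone, then addition–elimination of the ortho phenol onto the enaminone, is the standard chromone synthesis; no stereocentre is formed.

Step 2
Reactants: 3 5,6,7-trimethoxy-4H-chromen-4-one; 4 phenylboronic acid
Product: 5 (S)-5,6,7-trimethoxy-2-phenylchroman-4-one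
Conditions: Pd(OCOCF3)2 (5 mol %), (R)-t-BuPyOx (6 mol %), NH4PF6 (30 mol %), H2O (5 equiv), ClCH2CH2Cl, 60 °C
Reagents that add atoms: none
Why: Pd(II)/pyridine-oxazoline-catalysed asymmetric conjugate addition of arylboronic acids to chromones is a known route to flavanones; C2 is set by the ligand, the R ligand being the antipode of the one that gives R β-aryl ketones from cyclic enones.

Step 3
Reactants: 5 (S)-5,6,7-trimethoxy-2-phenylchroman-4-one
Product: 6 (2S,4S)-5,6,7-trimethoxy-2-phenylchroman-4-ol
Conditions: NaBH4, MeOH/THF, 0 °C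
Reagents that add atoms: none
Why: Borohydride reduction of flavanones delivers hydride along the pseudo-axial trajectory with the 2-phenyl group pseudo-equatorial, which should give the 2,4-cis (4S) alcohol.

Step 4
Reactants: 6 (2S,4S)-5,6,7-trimethoxy-2-phenylchroman-4-ol
Product: 7 (2S,4R)-5,6,7-trimethoxy-2-phenylchroman-4-yl 4-nitrobenzoate
Conditions: 4-nitrobenzoic acid, PPh3, DIAD, toluene, 0 °C to rt
Reagents that add atoms: 4-nitrobenzoic acid, O=C(O)c1ccc(cc1)[N+](=O)[O-]
Why: Mitsunobu esterification inverts C4 to the 2,4-trans (4R) ester; an SN1 leak should end trans as well, because a pseudo-equatorial C4–O is pushed by the peri 5-OMe.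

Step 5
Reactants: 7 (2S,4R)-5,6,7-trimethoxy-2-phenylchroman-4-yl 4-nitrobenzoate
Product: 8 (2S,4R)-5,6,7-trimethoxy-2-phenylchroman-4-ol
Conditions: K2CO3 (cat.), MeOH/THF, rt
Reagents that add atoms: none
Why: Base-catalysed methanolysis cleaves the acyl–O bond, so C4 keeps its configuration.

Step 6
Reactants: 9 3,4,5-trimethoxyphenol
Product: 10 6-hydroxy-2,3,4-trimethoxybenzaldehyde
Conditions: MgCl2, Et3N, (CH2O)n, MeCN, reflux
Reagents that add atoms: paraformaldehyde (formaldehyde), C=O
Why: Magnesium phenoxide-directed ortho-formylation (Casnati–Skattebøl) places the formyl group ortho to the hydroxyl; the two ortho positions are equivalent and the para position is blocked.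

Step 7
Reactants: 10 6-hydroxy-2,3,4-trimethoxybenzaldehyde
Product: 11 6-[(tert-butyldimethylsilyl)oxy]-2,3,4-trimethoxybenzaldehyde
Conditions: TBSCl, imidazole, DMF, rt
Reagents that add atoms: tert-butyldimethylsilyl chloride, CC(C)(C)[Si](C)(C)Cl
Why: Standard silylation of the only free phenol.

Step 8
Reactants: 11 6-[(tert-butyldimethylsilyl)oxy]-2,3,4-trimethoxybenzaldehyde
Product: 12 6-[(tert-butyldimethylsilyl)oxy]-2-hydroxy-3,4-dimethoxybenzaldehyde
Conditions: BCl3 (1.1 equiv), CH2Cl2, −78 to −40 °C; then H2O
Reagents that add atoms: none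
Why: Carbonyl-directed demethylation: BCl3 chelated between the formyl oxygen and the ortho methoxy oxygen cleaves only that methyl ether, the other ortho oxygen being a silyl ether.

Step 9
Reactants: 12 6-[(tert-butyldimethylsilyl)oxy]-2-hydroxy-3,4-dimethoxybenzaldehyde
Product: 13 3-[(tert-butyldimethylsilyl)oxy]-2-formyl-5,6-dimethoxyphenyl pivalate
Conditions: PivCl, Et3N, DMAP (cat.), CH2Cl2, 0 °C to rt
Reagents that add atoms: pivaloyl chloride, CC(C)(C)C(=O)Cl
Why: DMAP-catalysed acylation of the hydrogen-bonded phenol makes O5 non-nucleophilic and installs the acyl group needed in step 12.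

Step 10
Reactants: 13 3-[(tert-butyldimethylsilyl)oxy]-2-formyl-5,6-dimethoxyphenyl pivalate; 14 styrene
Product: 15 (2S,4R)-4-[(tert-butyldimethylsilyl)oxy]-6,7-dimethoxy-2-phenylchroman-5-yl pivalate
Conditions: chiral IDPi (imidodiphosphorimidate) Brønsted acid (3 mol %, antipode giving 2S), styrene (3 equiv), CH2Cl2, −60 °C
Reagents that add atoms: none
Why: Proposed new method: a silylium ion paired with the chiral IDPi anion (formed by protodesilylation of a trace of 13) silylates the formyl oxygen to a benzylic silyloxycarbenium ion, the O-silylated form of the o-quinone methide O1=C8a–C4a=C4; styrene adds with its CH2 terminus to C4, and the C2 benzylic cation is captured by the silyl ether oxygen O1, whose TBS group returns to the anion and is carried to the next aldehyde (net shift of silicon from O1 to O4, no by-product). The closest known reaction types are the IDPi-catalysed asymmetric intermolecular Prins reaction of styrenes with aldehydes and the Lewis acid-catalysed [4+2] of salicylaldehyde-derived oxocarbenium ions with styrenes to 4-alkoxyflavans. The pyran ring closes in a stepwise polar formal [4+2]: the C3–C4 bond first, then six-membered C2–O1 closure through a chair-like transition state. C4 is set by the chiral anion, which shields one face of the planar oxocarbenium ion; C2 follows it (phenyl pseudo-equatorial, C4–OSi pseudo-axial because a pseudo-equatorial C4–O would clash with the peri C5 pivalate), so the two centres form as a pair and only C2 has to last, C4 being flattened again in step 12. The step needs regiocontrol of the closure and fast intramolecular capture of the cation: only O1 can close (O5 is acylated and the formyl carbon already sits on C4a), and its ortho position should make capture faster than attack by a second aldehyde or by styrene.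

Step 11
Reactants: 15 (2S,4R)-4-[(tert-butyldimethylsilyl)oxy]-6,7-dimethoxy-2-phenylchroman-5-yl pivalate
Product: 16 (2S,4R)-4-hydroxy-6,7-dimethoxy-2-phenylchroman-5-yl pivalate
Conditions: TBAF, AcOH (1:1), THF, 0 °C to rt
Reagents that add atoms: none
Why: Buffered fluoride removes the secondary silyl ether without leaving a free alkoxide, so the aryl pivalate should stay on O5; the C4 configuration is of no consequence.

Step 12
Reactants: 16 (2S,4R)-4-hydroxy-6,7-dimethoxy-2-phenylchroman-5-yl pivalate; 8 (2S,4R)-5,6,7-trimethoxy-2-phenylchroman-4-ol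
Product: 19 beilschmieflavonoid B, via C4-pivalate phenoxide 17 (not isolated), via o-quinone methide 18 (not isolated)
Conditions: 8 (3.0 equiv), t-BuMgCl (2.9 equiv), THF, 0 °C; then 16 added slowly, −40 to 0 °C; pH 7 buffer
Reagents that add atoms: none
Why: The C4 alkoxide takes the pivaloyl group from the peri O5 (six-membered transition state) and the resulting phenoxide expels pivalate to the o-quinone methide 18, a known way to generate such species from o-acyloxybenzyl alkoxides; the alkoxide of 8, which cannot ionise under base, adds to C4 pseudo-axially and trans to the pseudo-equatorial C2 phenyl (also the stable arrangement, since a pseudo-equatorial C4–O is pushed by the C5 oxygen), while C2 of unit A and both centres of 8 are untouched.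

## Compound list

1 | 1-(6-hydroxy-2,3,4-trimethoxyphenyl)ethan-1-one | CC(=O)c1c(O)cc(OC)c(OC)c1OC | starting material
2 | (E)-3-(dimethylamino)-1-(6-hydroxy-2,3,4-trimethoxyphenyl)prop-2-en-1-one | CN(C)/C=C/C(=O)c1c(O)cc(OC)c(OC)c1OC | intermediate
3 | 5,6,7-trimethoxy-4H-chromen-4-one | O=c1ccoc2cc(OC)c(OC)c(OC)c12 | intermediate
4 | phenylboronic acid | OB(O)c1ccccc1 | starting material
5 | (S)-5,6,7-trimethoxy-2-phenylchroman-4-one | O=C1C[C@@H](c2ccccc2)Oc2cc(OC)c(OC)c(OC)c21 | intermediate
6 | (2S,4S)-5,6,7-trimethoxy-2-phenylchroman-4-ol (2,4-cis) | O[C@H]1C[C@@H](c2ccccc2)Oc2cc(OC)c(OC)c(OC)c21 | intermediate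
7 | (2S,4R)-5,6,7-trimethoxy-2-phenylchroman-4-yl 4-nitrobenzoate (2,4-trans) | O=C(O[C@@H]1C[C@@H](c2ccccc2)Oc2cc(OC)c(OC)c(OC)c21)c1ccc(cc1)[N+](=O)[O-] | intermediate
8 | (2S,4R)-5,6,7-trimethoxy-2-phenylchroman-4-ol (2,4-trans, unit B) | O[C@@H]1C[C@@H](c2ccccc2)Oc2cc(OC)c(OC)c(OC)c21 | intermediate
9 | 3,4,5-trimethoxyphenol | COc1cc(O)cc(OC)c1OC | starting material
10 | 6-hydroxy-2,3,4-trimethoxybenzaldehyde | COc1cc(O)c(C=O)c(OC)c1OC | intermediate
11 | 6-[(tert-butyldimethylsilyl)oxy]-2,3,4-trimethoxybenzaldehyde | COc1cc(O[Si](C)(C)C(C)(C)C)c(C=O)c(OC)c1OC | intermediate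
12 | 6-[(tert-butyldimethylsilyl)oxy]-2-hydroxy-3,4-dimethoxybenzaldehyde | COc1cc(O[Si](C)(C)C(C)(C)C)c(C=O)c(O)c1OC | intermediate
13 | 3-[(tert-butyldimethylsilyl)oxy]-2-formyl-5,6-dimethoxyphenyl pivalate | COc1cc(O[Si](C)(C)C(C)(C)C)c(C=O)c(OC(=O)C(C)(C)C)c1OC | intermediate
14 | styrene | C=Cc1ccccc1 | starting material
15 | (2S,4R)-4-[(tert-butyldimethylsilyl)oxy]-6,7-dimethoxy-2-phenylchroman-5-yl pivalate | COc1cc2c(c(OC(=O)C(C)(C)C)c1OC)[C@H](O[Si](C)(C)C(C)(C)C)C[C@@H](c1ccccc1)O2 | intermediate
16 | (2S,4R)-4-hydroxy-6,7-dimethoxy-2-phenylchroman-5-yl pivalate | COc1cc2c(c(OC(=O)C(C)(C)C)c1OC)[C@H](O)C[C@@H](c1ccccc1)O2 | intermediate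
17 | (2S,4R)-5-hydroxy-6,7-dimethoxy-2-phenylchroman-4-yl pivalate (present as its magnesium phenoxide) | COc1cc2c(c(O)c1OC)[C@H](OC(=O)C(C)(C)C)C[C@@H](c1ccccc1)O2 | intermediate
18 | (S)-6,7-dimethoxy-2-phenyl-2,3-dihydro-5H-chromen-5-one (o-quinone methide, C4a=C4 and C5=O) | COC1=C(OC)C(=O)C2=CC[C@@H](c3ccccc3)OC2=C1 | intermediate
19 | beilschmieflavonoid B | COc1cc2c(c(O)c1OC)[C@H](O[C@@H]1C[C@@H](c3ccccc3)Oc3cc(OC)c(OC)c(OC)c31)C[C@@H](c1ccccc1)O2 | target

## Step count and risks

Total step count: 12. Longest linear sequence: 7 steps (9 to 19, steps 6 to 12); the unit B branch has 5 steps before the coupling.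

Steps most likely to fail:

1. Step 10 (Proposed new method). The chiral ion pair may not discriminate the faces well enough, or the C2 cation may be captured by a second aldehyde or by styrene before O1 closes, which would lower the optical purity at C2 or the yield. Fallback by known chemistry, setting out from flavanone 5, whose C2 centre is already fixed by step 2: BCl3 (CH2Cl2, −78 to 0 °C) should cleave only the carbonyl-chelated 5-methyl ether to give (S)-5-hydroxy-6,7-dimethoxy-2-phenylchroman-4-one F1. Pivaloylation (PivCl, Et3N, DMAP) should give (S)-6,7-dimethoxy-4-oxo-2-phenylchroman-5-yl pivalate F2. Luche reduction (NaBH4, CeCl3, MeOH, −78 °C, cold quench) should give (2S,4S)-4-hydroxy-6,7-dimethoxy-2-phenylchroman-5-yl pivalate F3. F3 is taken through the conditions of step 12 in place of 16; its acyl-shifted phenoxide (2S,4S)-5-hydroxy-6,7-dimethoxy-2-phenylchroman-4-yl pivalate F4 (not isolated) should collapse to the same quinone methide 18, so the route is rejoined at 19.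

2. Step 12. The quinone methide may lose a C3 proton and isomerise to the flav-3-ene before it is captured, or be captured by the alkoxide of 16 instead of that of 8. Fallback, setting out from 16: reductive removal of the pivaloyl group (DIBAL-H, CH2Cl2, −78 °C) should give (2S,4R)-6,7-dimethoxy-2-phenylchromane-4,5-diol F5. The quinone methide is then generated without base, by thermal dehydration of this o-hydroxybenzyl alcohol in the presence of 8 (3 equiv, 4 Å molecular sieves, toluene, 60 °C); capture by the neutral alcohol should lead back to 19.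

3. Step 8. BCl3 may also cleave the aryl silyl ether, or the crowded central 3-methoxy group may be cleaved instead of the chelated one. Fallback, setting out from 10: both chelating positions are freed first, excess BCl3 (3 equiv, CH2Cl2, 0 °C to rt) giving 2,6-dihydroxy-3,4-dimethoxybenzaldehyde F6. The two hydroxyls are then told apart by their surroundings: TBSCl (1.0 equiv) with imidazole at 0 °C should silylate the less hindered hydroxyl, the one flanked by H and not by OMe, which leads back to 12.

Further compounds
F1 | step 10 | (S)-5-hydroxy-6,7-dimethoxy-2-phenylchroman-4-one | O=C1C[C@@H](c2ccccc2)Oc2cc(OC)c(OC)c(O)c21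
F2 | step 10 | (S)-6,7-dimethoxy-4-oxo-2-phenylchroman-5-yl pivalate | O=C1C[C@@H](c2ccccc2)Oc2cc(OC)c(OC)c(OC(=O)C(C)(C)C)c21
F3 | step 10 | (2S,4S)-4-hydroxy-6,7-dimethoxy-2-phenylchroman-5-yl pivalate | COc1cc2c(c(OC(=O)C(C)(C)C)c1OC)[C@@H](O)C[C@@H](c1ccccc1)O2
F4 | step 10 | (2S,4S)-5-hydroxy-6,7-dimethoxy-2-phenylchroman-4-yl pivalate (magnesium phenoxide, not isolated) | COc1cc2c(c(O)c1OC)[C@@H](OC(=O)C(C)(C)C)C[C@@H](c1ccccc1)O2
F5 | step 12 | (2S,4R)-6,7-dimethoxy-2-phenylchromane-4,5-diol | COc1cc2c(c(O)c1OC)[C@H](O)C[C@@H](c1ccccc1)O2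
F6 | step 8 | 2,6-dihydroxy-3,4-dimethoxybenzaldehyde | COc1cc(O)c(C=O)c(O)c1OC
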